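The ratio we carry is isomer gained per minute over target standing, read from the late part of the amber run.

- amber: substrate 0.050 M; run made earlier
- flask: substrate 0.10 M; time 5.0 h

amber run (percent of the substrate charged)

| time / min | target / % | isomer of the product / % |
|---|---|---|
| 4.00 | 7.9 | 0.7 |
| 8.00 | 16.7 | 0.7 |
| 12.0 | 22.3 | 1.5 |
| 15.0 | 24.5 | 1.7 |
| 20.0 | 27.0 | 2.7 |
| 25.0 | 28.3 | 4.3 |
| 30.0 | 30.0 | 4.4 |

(scatter of a reading: 0.3 percentage points)

* share of target in target plus isomer of the product at 80 s
* share of target in target plus isomer of the product at 5.0 h

- what was read earlier has a scatter of 0.3 percentage points, one standard deviation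

Between 15.0 min and 30.0 min the amber run gains isomer at a fraction of the charge per minute, over a mean target fraction:

gain = 0.00180 min⁻¹, mean target = 0.272

drain = 0.00661 min⁻¹, half-life = 1.75 h

We call this the drain half-life: the time in which this loss, taken as first order, halves the target.

But the isomer might come straight from substrate. Against that, the amber run's early gain of 0.00113 min⁻¹ is slower than the late one, while target stock grew, so we read the isomer as coming from target. Yet that late gain is 2.7 percentage points under a scatter of 0.3 points.

The new flask has twice the charge of the amber run. The drain carries no concentration if it is first order, and the amber run can't test that.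

The flask's 5.0 h then counts:

n = 2.86 half-lives, one-way share = 13.8%

Another doubt: the readings stop after 0.286 half-lives, so they don't test a way back. We therefore take 13.8% as our low estimate, and expect the share near its resting value by 5.0 h. For 80 s the nearest figure is the amber share at 4.00 min, 91.9%, a later moment and a rough reading.

The forecast differs from both figures, with 96% and 30%: “the isomer should dominate or rival the target”.

The flask gives 96.0% and 53.3%.

    substrate → intermediate (k = 0.0730 min⁻¹)
    intermediate ⇌ target (K = 2.20, k = 0.330 min⁻¹)
    intermediate ⇌ isomer of the product (K = 2.10, k = 0.0130 min⁻¹)
    2 substrate → self-condensation product (k = 1.70 L mol⁻¹ min⁻¹)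

In this flask the share goes from 61.2% after 2.50 h to 53.3% after 5.00 h and 51.2% after 50.0 h, so at the count of 2.86 half-lives it stands 2.2 points above its later figure, and above the one-way 13.8%. The neighbouring flask, charged with 0.040 M of substrate, counts the same 2.86 half-lives, the drain taken as first order. It gives 53.4%, with target at 24.3% of its charge against 16.0% in this flask.

Readings and results are calculated for an exercise; noise was put on by code.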